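**Plan**

- Retrosynthesis: after the acid and the methyl ether are unmasked, the C4–C4a bond of the chroman is cut by moving C4 back onto C8a, which contracts the ring to a spiro tetrahydrofuran (a 1-oxaspiro[4.5]deca-6,9-dien-8-one). Then follow the O1–C8a bond (phenol dearomatization), the aryl–CH2 bond (B-alkyl Suzuki coupling, made at the carbon that later becomes C8a), the C2=C3 bond of the acid chain (Still–Gennari) and its C3–C4 bond (aza-enolate alkylation).
- Enabling feature: O1 (on C8a) and the methoxy oxygen (on C6) are para on the benzene ring and C4 sits ortho to O1. This is the product pattern of a dienone–phenol shift in a 4-alkoxy-4-alkylcyclohexa-2,5-dienone; the C8 methyl blocks the other ortho carbon, so only C4a can take up C4 and rearomatize.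
- Forward: the chain is built on (R)-linalool (C8 oxidation, two-carbon extension, (Z)-olefination), and the phenol is joined through the vinyl group. The five-membered ring O1–C2–C3–C4–C8a is closed by oxidative spiroetherification, and the six-membered ring O1–C2–C3–C4–C4a–C8a arises from it by a 1,2-shift of C4; O-methylation and saponification finish.
- Stereochemistry: C2 (R) is the carbinol carbon of (R)-linalool and none of its four bonds is ever broken; 6E comes from the (E)-selective SeO2 oxidation, 2Z from the Still–Gennari olefination.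
- Locants: chroman numbering (O1, C2, C3, C4, C4a, C5–C8, C8a) for the ring system, nonadienoic acid numbering for the chain.

Key step: step 7

Remark: (R)-(−)-linalool is assumed to be bought in high enantiomeric purity (the route cannot raise it), and imine 5 is assumed to be a stock reagent (it also forms on mixing acetaldehyde with tert-butylamine).

**Route**

Step 1
Reactants: 1 (R)-(−)-linalool, (3R)-3,7-dimethylocta-1,6-dien-3-ol
Product: 2 (2E,6R)-2,6-dimethylocta-2,7-diene-1,6-diol
Conditions: SeO2 (cat.), t-BuOOH, salicylic acid (cat.), CH2Cl2, 0 °C → rt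
Reagents that add atoms: selenium dioxide, O=[Se]=O (oxygen carrier); tert-butyl hydroperoxide, CC(C)(C)OO (terminal oxygen source)
Why: Riley allylic oxidation (ene reaction, then 2,3-sigmatropic shift) should attack the electron-rich trisubstituted alkene at its (E)-methyl group, the vinyl group having no allylic hydrogen, so that the (E)-allylic alcohol forms and the carbinol stereocenter is untouched.

Step 2
Reactants: 2 (2E,6R)-2,6-dimethylocta-2,7-diene-1,6-diol
Product: 4 (3R,6E)-8-bromo-3,7-dimethylocta-1,6-dien-3-ol, via allylic mesylate 3 (not isolated)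
Conditions: MsCl, Et3N, THF, −40 °C; then LiBr, −40 → 0 °C
Reagents that add atoms: lithium bromide, [Li+].[Br-]
Why: Chemoselective sulfonylation of the primary allylic hydroxyl (the tertiary one is inert at this temperature) followed by SN2 displacement with bromide should give the (E)-allylic bromide without allylic transposition.

Step 3
Reactants: 4 (3R,6E)-8-bromo-3,7-dimethylocta-1,6-dien-3-ol; 5 acetaldehyde N-tert-butylimine
Product: 7 (4E,8R)-8-hydroxy-4,8-dimethyldeca-4,9-dienal, via N-tert-butyl imine 6 (not isolated)
Conditions: 5, LiN(i-Pr)2 (excess), THF, −78 °C; add 4, −78 → −20 °C; then aq. AcOH/NaOAc (pH 4.5), 0 °C → rt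
Reagents that add atoms: water, O
Why: Metalloenamine (aza-enolate) alkylation should attack the primary allylic bromide in SN2 fashion with the (E)-alkene kept, one extra equivalent of base taking the hydroxyl proton, and buffered hydrolysis of imine 6 frees the aldehyde without ionizing the tertiary allylic alcohol.

Step 4
Reactants: 7 (4E,8R)-8-hydroxy-4,8-dimethyldeca-4,9-dienal; 8 ethyl 2-[bis(2,2,2-trifluoroethoxy)phosphoryl]propanoate
Product: 9 ethyl (2Z,6E,10R)-10-hydroxy-2,6,10-trimethyldodeca-2,6,11-trienoate
Conditions: 8, KN(SiMe3)2, 18-crown-6, THF, −78 °C; then 7, −78 °C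
Reagents that add atoms: none
Why: Still–Gennari olefination, in which the electron-poor bis(trifluoroethyl) phosphonate makes elimination from the kinetic adduct fast, should give the (Z)-2-methyl enoate (ester cis to the chain) from this unbranched aldehyde.

Step 5
Reactants: 9 ethyl (2Z,6E,10R)-10-hydroxy-2,6,10-trimethyldodeca-2,6,11-trienoate; 10 4-bromo-3-methylphenol
Product: 12 ethyl (2Z,6E,10R)-10-hydroxy-12-(4-hydroxy-2-methylphenyl)-2,6,10-trimethyldodeca-2,6-dienoate, via B-alkyl-9-BBN adduct 11 (not isolated)
Conditions: 9-BBN-H dimer (excess), THF, 0 °C → rt; then 10, Pd(OAc)2, SPhos, K3PO4, H2O, THF, 65 °C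
Reagents that add atoms: none
Why: 9-BBN should add only to the monosubstituted vinyl group (anti-Markovnikov, the trisubstituted alkenes and the enoate being left), and B-alkyl Suzuki–Miyaura coupling of 11 with the aryl bromide forms the aryl–CH2 bond para to the phenol oxygen, the free hydroxyls being covered by excess borane and base.

Step 6
Reactants: 12 ethyl (2Z,6E,10R)-10-hydroxy-12-(4-hydroxy-2-methylphenyl)-2,6,10-trimethyldodeca-2,6-dienoate
Product: 13 ethyl (2Z,6E)-9-[(2R)-2,6-dimethyl-8-oxo-1-oxaspiro[4.5]deca-6,9-dien-2-yl]-2,6-dimethylnona-2,6-dienoate (both configurations at the spiro carbon, which is the later C8a)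
Conditions: PhI(OAc)2, (CF3)2CHOH/CH2Cl2, 0 °C; aq. NaHCO3 work-up
Reagents that add atoms: none
Why: Oxidative phenol dearomatization with a trivalent iodine reagent should give a phenoxenium-type species that the tethered tertiary hydroxyl traps at the para carbon (5-exo spiroetherification) faster than the isolated alkenes react; the spiro center is uncontrolled and is erased in step 7.

Step 7
Reactants: 13 ethyl (2Z,6E)-9-[(2R)-2,6-dimethyl-8-oxo-1-oxaspiro[4.5]deca-6,9-dien-2-yl]-2,6-dimethylnona-2,6-dienoate
Product: 14 ethyl (2Z,6E)-9-[(2R)-6-hydroxy-2,8-dimethyl-3,4-dihydro-2H-chromen-2-yl]-2,6-dimethylnona-2,6-dienoate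
Conditions: BF3·OEt2, CH2Cl2, −40 → 0 °C; aq. NaHCO3 quench
Reagents that add atoms: none
Why: BF3 binds the dienone oxygen of 13 and makes the carbocycle a pentadienyl cation, whereupon the C4–C8a bond of the tetrahydrofuran ring shifts suprafacially to the unsubstituted neighbouring carbon (the later C4a) and the proton on that carbon is lost to restore the benzene ring. This is the dienone–phenol rearrangement in its quinol ether form, the closest known cases being the acid-induced conversion of 4-alkoxy-4-alkylcyclohexa-2,5-dienones into hydroquinone monoethers. The dihydropyran ring O1–C2–C3–C4–C4a–C8a is therefore not closed by a new bond at O1 or C2 but by one-carbon ring expansion of the five-membered ring O1–C2–C3–C4–C8a through a 1,2-alkyl shift. No stereocenter is created: the spiro center becomes the aromatic C8a, so both epimers of 13 converge, and C2 keeps the (R) configuration of linalool because none of its bonds takes part. Two selectivities are needed: carbon must migrate and not oxygen, which is secured because only the carbon shift leaves the charge on C8a as an oxocarbenium ion of O1, and the terminus must be C4a and not the methyl-bearing C8, which is secured because a shift to C8 gives a cation that cannot lose a proton and reverts. The aprotic Lewis acid at low temperature is chosen so that the chain alkenes and the tertiary C2–O1 bond are not ionized.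

Step 8
Reactants: 14 ethyl (2Z,6E)-9-[(2R)-6-hydroxy-2,8-dimethyl-3,4-dihydro-2H-chromen-2-yl]-2,6-dimethylnona-2,6-dienoate
Product: 15 ethyl (2Z,6E)-9-[(2R)-6-methoxy-2,8-dimethyl-3,4-dihydro-2H-chromen-2-yl]-2,6-dimethylnona-2,6-dienoate
Conditions: MeI, K2CO3, acetone, 50 °C
Reagents that add atoms: iodomethane, CI
Why: Williamson ether synthesis on the unhindered C6 phenoxide should proceed cleanly, the (Z)-enoate and the tertiary aryl ether being inert to K2CO3.

Step 9
Reactants: 15 ethyl (2Z,6E)-9-[(2R)-6-methoxy-2,8-dimethyl-3,4-dihydro-2H-chromen-2-yl]-2,6-dimethylnona-2,6-dienoate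
Product: 16 (2Z,6E)-9-[(2R)-6-methoxy-2,8-dimethyl-3,4-dihydro-2H-chromen-2-yl]-2,6-dimethylnona-2,6-dienoic acid (CNP0171841.1)
Conditions: LiOH, THF/H2O, rt → 40 °C; then aq. HCl to pH 3, 0 °C
Reagents that add atoms: lithium hydroxide, [Li+].[OH-]
Why: Mild saponification (acyl–oxygen cleavage) of the ethyl ester should leave the (2Z) geometry and the chroman untouched, and acidification frees the acid.

**Compound list**

1 | (R)-(−)-linalool, (3R)-3,7-dimethylocta-1,6-dien-3-ol | C=C[C@](C)(O)CCC=C(C)C | starting material
2 | (2E,6R)-2,6-dimethylocta-2,7-diene-1,6-diol | C=C[C@](C)(O)CC/C=C(\C)CO | intermediate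
3 | (2E,6R)-6-hydroxy-2,6-dimethylocta-2,7-dien-1-yl methanesulfonate | C=C[C@](C)(O)CC/C=C(\C)COS(C)(=O)=O | intermediate
4 | (3R,6E)-8-bromo-3,7-dimethylocta-1,6-dien-3-ol | C=C[C@](C)(O)CC/C=C(\C)CBr | intermediate
5 | acetaldehyde N-tert-butylimine (N-tert-butylethanimine) | CC=NC(C)(C)C | starting material
6 | (3R,6E)-10-(tert-butylimino)-3,7-dimethyldeca-1,6-dien-3-ol | C=C[C@](C)(O)CC/C=C(\C)CCC=NC(C)(C)C | intermediate
7 | (4E,8R)-8-hydroxy-4,8-dimethyldeca-4,9-dienal | C=C[C@](C)(O)CC/C=C(\C)CCC=O | intermediate
8 | ethyl 2-[bis(2,2,2-trifluoroethoxy)phosphoryl]propanoate | CCOC(=O)C(C)P(=O)(OCC(F)(F)F)OCC(F)(F)F | starting material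
9 | ethyl (2Z,6E,10R)-10-hydroxy-2,6,10-trimethyldodeca-2,6,11-trienoate | C=C[C@](C)(O)CC/C=C(\C)CC/C=C(/C)C(=O)OCC | intermediate
10 | 4-bromo-3-methylphenol | Cc1cc(O)ccc1Br | starting material
11 | ethyl (2Z,6E,10S)-12-(9-borabicyclo[3.3.1]nonan-9-yl)-10-hydroxy-2,6,10-trimethyldodeca-2,6-dienoate (same spatial arrangement as 9; the descriptor changes with the boron substituent) | C1CCC2CCCC1B2CC[C@](C)(O)CC/C=C(\C)CC/C=C(/C)C(=O)OCC | intermediate
12 | ethyl (2Z,6E,10R)-10-hydroxy-12-(4-hydroxy-2-methylphenyl)-2,6,10-trimethyldodeca-2,6-dienoate | Cc1cc(O)ccc1CC[C@](C)(O)CC/C=C(\C)CC/C=C(/C)C(=O)OCC | intermediate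
13 | ethyl (2Z,6E)-9-[(2R)-2,6-dimethyl-8-oxo-1-oxaspiro[4.5]deca-6,9-dien-2-yl]-2,6-dimethylnona-2,6-dienoate, two epimers at the spiro carbon | CC1=CC(=O)C=CC12CC[C@@](C)(CC/C=C(\C)CC/C=C(/C)C(=O)OCC)O2 | intermediate
14 | ethyl (2Z,6E)-9-[(2R)-6-hydroxy-2,8-dimethyl-3,4-dihydro-2H-chromen-2-yl]-2,6-dimethylnona-2,6-dienoate | Oc1cc(C)c2c(c1)CC[C@@](C)(CC/C=C(\C)CC/C=C(/C)C(=O)OCC)O2 | intermediate
15 | ethyl (2Z,6E)-9-[(2R)-6-methoxy-2,8-dimethyl-3,4-dihydro-2H-chromen-2-yl]-2,6-dimethylnona-2,6-dienoate | COc1cc(C)c2c(c1)CC[C@@](C)(CC/C=C(\C)CC/C=C(/C)C(=O)OCC)O2 | intermediate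
16 | (2Z,6E)-9-[(2R)-6-methoxy-2,8-dimethyl-3,4-dihydro-2H-chromen-2-yl]-2,6-dimethylnona-2,6-dienoic acid | COc1cc(C)c2c(c1)CC[C@@](C)(CC/C=C(\C)CC/C=C(/C)C(=O)O)O2 | target

**Count**

Total steps: 9. Longest linear sequence: 9 steps (1 → 16).

**Steps most likely to fail**

Step 7 (ring expansion). What may go wrong: the shift of C4 may go toward the methyl-bearing carbon and end in a methyl migration, the tertiary C2–O1 bond may ionize under the Lewis acid with loss of configuration, or the cation may be captured by the C6=C7 chain alkene. The fallback sets out from 9 and comes back at 15, by-passing 12 to 14; the O1–C8a bond is made last by cross-coupling instead of by dearomatization. Commercial 4-methoxy-2-methylaniline would be iodinated ortho to nitrogen (ICl, CaCO3, CH2Cl2/MeOH) to 2-iodo-4-methoxy-6-methylaniline F1, and Sandmeyer bromination (t-BuONO, CuBr2, MeCN) should give 2-bromo-1-iodo-5-methoxy-3-methylbenzene F2. Hydroboration of 9 with 9-BBN to adduct 11 as in step 5 and Suzuki–Miyaura coupling at the carbon–iodine bond of F2 (Pd(dppf)Cl2, K3PO4, THF/H2O, 40 °C) should give ethyl (2Z,6E,10R)-12-(2-bromo-5-methoxy-3-methylphenyl)-10-hydroxy-2,6,10-trimethyldodeca-2,6-dienoate F3. Intramolecular palladium-catalysed aryl ether formation from the tertiary alkoxide (Buchwald–Hartwig etherification; Pd(OAc)2, 2-(di-tert-butylphosphino)-1,1'-binaphthyl, Cs2CO3, toluene, 80 °C) closes the chroman without touching any bond at C2 and gives 15.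

Step 3 (two-carbon extension). What may go wrong: the lithium alkoxide formed from the free hydroxyl may close onto the allylic bromide in SN2' fashion (tetrahydrofuran formation), the aza-enolate may attack with allylic transposition, or the hydrolysis may ionize the tertiary allylic alcohol. The fallback sets out from 4 and comes back at 7, using a soft enolate that does not deprotonate the hydroxyl. Alkylation of dimethyl malonate (NaH, THF, 0 °C → rt) with 4 should give dimethyl 2-[(2E,6R)-6-hydroxy-2,6-dimethylocta-2,7-dien-1-yl]propanedioate F4. Krapcho dealkoxycarbonylation (LiCl, wet DMSO, 140 °C) should give methyl (4E,8R)-8-hydroxy-4,8-dimethyldeca-4,9-dienoate F5, and half-reduction with i-Bu2AlH (CH2Cl2, −78 °C) gives aldehyde 7.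

Step 5 (hydroboration and B-alkyl coupling). What may go wrong: slow oxidative addition to the electron-rich bromophenoxide, protodeboronation or β-hydride loss from the alkylpalladium species, and interference of the borane-bound tertiary hydroxyl. The fallback sets out from 9 (with 10) and comes back at 12, joining the fragments at the alkene level. A Heck reaction of 9 with 10 (Pd(OAc)2, P(o-tol)3, Et3N, MeCN, 80 °C) at the unsubstituted vinyl terminus should give ethyl (2Z,6E,10R,11E)-10-hydroxy-12-(4-hydroxy-2-methylphenyl)-2,6,10-trimethyldodeca-2,6,11-trienoate F6. Diimide, generated from 2-nitrobenzenesulfonohydrazide and Et3N (CH2Cl2, rt), should saturate only the disubstituted styrene double bond and give 12.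

**Further compounds**

F1 | step 7 | 2-iodo-4-methoxy-6-methylaniline | COc1cc(C)c(N)c(I)c1
F2 | step 7 | 2-bromo-1-iodo-5-methoxy-3-methylbenzene | COc1cc(C)c(Br)c(I)c1
F3 | step 7 | ethyl (2Z,6E,10R)-12-(2-bromo-5-methoxy-3-methylphenyl)-10-hydroxy-2,6,10-trimethyldodeca-2,6-dienoate | COc1cc(C)c(Br)c(c1)CC[C@](C)(O)CC/C=C(\C)CC/C=C(/C)C(=O)OCC
F4 | step 3 | dimethyl 2-[(2E,6R)-6-hydroxy-2,6-dimethylocta-2,7-dien-1-yl]propanedioate | C=C[C@](C)(O)CC/C=C(\C)CC(C(=O)OC)C(=O)OC
F5 | step 3 | methyl (4E,8R)-8-hydroxy-4,8-dimethyldeca-4,9-dienoate | C=C[C@](C)(O)CC/C=C(\C)CCC(=O)OC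
F6 | step 5 | ethyl (2Z,6E,10R,11E)-10-hydroxy-12-(4-hydroxy-2-methylphenyl)-2,6,10-trimethyldodeca-2,6,11-trienoate | Cc1cc(O)ccc1/C=C/[C@](C)(O)CC/C=C(\C)CC/C=C(/C)C(=O)OCC
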